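**Retrosynthetic overview**
1. Target 8 ⇒ global O-debenzylation of the octa-O-benzyl biflavan 7, which already carries all four stereocentres.
2. 7 ⇒ the C6'(ring B, upper unit)–C8(ring A, lower unit) biaryl bond, made by Hiyama–Denmark coupling of benzoxasiline 4 with aryl bromide 5.
3. 4 ⇒ proposed hydroxyl-directed C6'–H silylation of tetrabenzyl ether 2; 5 ⇒ C8 bromination of the same 2.
4. 2 ⇒ (−)-epicatechin 1. No ring of the target is built: rings A, B and C of both units come intact from 1, and the only ring formed is the temporary six-membered Si,O ring of 4, opened again in the coupling.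

Assumption: (−)-epicatechin, (2R,3R), is taken as the commercial starting material and supplies all four stereocentres; the target SMILES gives no configuration for the C6'–C8 biaryl axis, so the axis is not controlled.

**Step 1**
Reactants: 1 (−)-epicatechin
Product: 2 tetrabenzyl ether 5,7,3',4'-tetra-O-benzyl-(−)-epicatechin
Conditions: BnBr (4.4 equiv), K2CO3 (5 equiv), DMF, 0 °C to rt, argon
Reagents that add atoms: benzyl bromide, BrCc1ccccc1
Why: Williamson etherification in which K2CO3 deprotonates only the four phenols (the C3 secondary alcohol stays free), and the weak base at or below room temperature does not open ring C, so the (2R,3R) centres of 1 are carried over unchanged.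

**Step 2**
Reactants: 2 tetrabenzyl ether 5,7,3',4'-tetra-O-benzyl-(−)-epicatechin
Product: 4 benzoxasiline O3,C6'-(diethylsilanediyl)-5,7,3',4'-tetra-O-benzyl-(−)-epicatechin (SiEt2 bonded to O3 and to C6' of ring B; six-membered 2,1-benzoxasiline ring cis-fused to ring C; 2R,3R), via hydrosilyl ether 3 (not isolated)
Conditions: Et2SiH2 (1.5 equiv), [Ir(cod)OMe]2 (0.5 mol%), THF, rt; evaporate; then [Ir(cod)OMe]2 (2 mol%), 3,4,7,8-tetramethyl-1,10-phenanthroline (5 mol%), norbornene (1.5 equiv), THF, 100 °C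
Reagents that add atoms: diethylsilane, CC[SiH2]CC
Why: Proposed new method: hydroxyl-directed dehydrogenative C–H silylation that closes a six-membered benzoxasiline on ring B of a flavan-3-ol; after the known iridium-catalysed O-silylation of the secondary alcohol, the Si–H bond of 3 adds to the phenanthroline-ligated monovalent iridium centre to give a trivalent iridium silyl hydride, norbornene takes up the hydrogen, and the tethered iridium silyl can reach only the two ortho C–H bonds of ring B (the C–H bonds at C2 and C4 would need a four-membered ring, and C1' and C4a carry no hydrogen), so C–H cleavage through a seven-membered metallacycle and C–Si reductive elimination give 4; C6'–H is chosen over C2'–H because C2' is flanked by the 3'-benzyloxy group and iridium silylation is sterically controlled, the cis relation of O3 and the C2 aryl group lets the ring close without strain, and no stereocentre is touched; the closest known reaction type is the iridium-catalysed ortho-silylation of benzylic alcohols to five-membered benzoxasiloles (and rhodium-catalysed δ-C–H silylation to six-membered oxasilinanes), not shown so far for a homobenzylic secondary alcohol of a flavan-3-ol.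

**Step 3**
Reactants: 2 tetrabenzyl ether 5,7,3',4'-tetra-O-benzyl-(−)-epicatechin
Product: 5 aryl bromide 8-bromo-5,7,3',4'-tetra-O-benzyl-(−)-epicatechin
Conditions: NBS (1.0 equiv), CH2Cl2, −78 °C to rt
Reagents that add atoms: N-bromosuccinimide, O=C1CCC(=O)N1Br
Why: Electrophilic aromatic bromination in which the phloroglucinol-type ring A reacts far faster than ring B or the benzyl rings, C8 being the established site of first attack in 5,7-di-O-benzyl flavan-3-ols with one equivalent of NBS; no stereocentre is touched.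

**Step 4**
Reactants: 4 benzoxasiline O3,C6'-(diethylsilanediyl)-5,7,3',4'-tetra-O-benzyl-(−)-epicatechin (1.3 equiv); 5 aryl bromide 8-bromo-5,7,3',4'-tetra-O-benzyl-(−)-epicatechin
Product: 7 octa-O-benzyl biflavan 5,7,3',4'-tetra-O-benzyl-(−)-epicatechin-(6'→8)-5,7,3',4'-tetra-O-benzyl-(−)-epicatechin (free 3-OH on both units), via sodium silanolate 6 (not isolated)
Conditions: Pd(OAc)2 (5 mol%), SPhos (2-dicyclohexylphosphino-2',6'-dimethoxybiphenyl, 10 mol%), NaOH (2 M aq, 3 equiv), 1,4-dioxane, 80 °C, degassed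
Reagents that add atoms: none
Why: Hiyama–Denmark cross-coupling in which hydroxide opens the Si–O bond of 4 to the arylsilanolate 6, zerovalent palladium inserts into the C8–Br bond of 5, the silanolate displaces bromide on palladium and the aryl group is transferred through the Pd–O–Si linkage before reductive elimination, so the C6'–C8 bond forms only where silicon and bromine were placed; the 3-OH of the upper unit is set free, no stereocentre is involved and the axis is left uncontrolled.

**Step 5**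
Reactants: 7 octa-O-benzyl biflavan 5,7,3',4'-tetra-O-benzyl-(−)-epicatechin-(6'→8)-5,7,3',4'-tetra-O-benzyl-(−)-epicatechin
Product: 8 target (−)-epicatechin-(6'→8)-(−)-epicatechin
Conditions: H2 (1 atm), Pd(OH)2/C, THF/MeOH/H2O (20:20:1), rt; filter under argon, lyophilise
Reagents that add atoms: none
Why: Heterogeneous catalytic hydrogenolysis of the eight aryl benzyl ethers under neutral conditions, which leaves the biaryl bond, the ring C ether bonds and the four stereocentres untouched.

**Compound list**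
1 | (−)-epicatechin, (2R,3R)-2-(3,4-dihydroxyphenyl)chromane-3,5,7-triol | Oc1cc(O)c2c(c1)O[C@H](c1ccc(O)c(O)c1)[C@H](O)C2 | starting material
2 | 5,7,3',4'-tetra-O-benzyl-(−)-epicatechin, (2R,3R)-5,7-bis(benzyloxy)-2-[3,4-bis(benzyloxy)phenyl]chroman-3-ol | c1ccccc1COc1cc(OCc2ccccc2)c2c(c1)O[C@H](c1ccc(OCc3ccccc3)c(OCc3ccccc3)c1)[C@H](O)C2 | intermediate
3 | 3-O-(diethylsilyl)-5,7,3',4'-tetra-O-benzyl-(−)-epicatechin (O–SiHEt2 at C3; 2R,3R) | c1ccccc1COc1cc(OCc2ccccc2)c2c(c1)O[C@H](c1ccc(OCc3ccccc3)c(OCc3ccccc3)c1)[C@H](O[SiH](CC)CC)C2 | intermediate (not isolated)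
4 | O3,C6'-(diethylsilanediyl)-5,7,3',4'-tetra-O-benzyl-(−)-epicatechin (2,1-benzoxasiline: SiEt2 bonded to O3 and to C6' of ring B; 2R,3R) | c1ccccc1COc1cc(OCc2ccccc2)c2c(c1)O[C@H](c1cc(OCc3ccccc3)c(OCc3ccccc3)cc1[Si]4(CC)CC)[C@H](O4)C2 | intermediate
5 | 8-bromo-5,7,3',4'-tetra-O-benzyl-(−)-epicatechin (2R,3R) | c1ccccc1COc1cc(OCc2ccccc2)c2c(c1Br)O[C@H](c1ccc(OCc3ccccc3)c(OCc3ccccc3)c1)[C@H](O)C2 | intermediate
6 | sodium diethyl(aryl)silanolate of 5,7,3',4'-tetra-O-benzyl-(−)-epicatechin (SiEt2ONa on C6' of ring B, free 3-OH; 2R,3R) | c1ccccc1COc1cc(OCc2ccccc2)c2c(c1)O[C@H](c1cc(OCc3ccccc3)c(OCc3ccccc3)cc1[Si](CC)(CC)[O-])[C@H](O)C2.[Na+] | intermediate (not isolated)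
7 | 5,7,3',4'-tetra-O-benzyl-(−)-epicatechin-(6'→8)-5,7,3',4'-tetra-O-benzyl-(−)-epicatechin (both units 2R,3R) | c1ccccc1COc1cc(OCc2ccccc2)c2c(c1)O[C@H](c1cc(OCc3ccccc3)c(OCc3ccccc3)cc1-c1c(OCc3ccccc3)cc(OCc3ccccc3)c3c1O[C@H](c1ccc(OCc4ccccc4)c(OCc4ccccc4)c1)[C@H](O)C3)[C@H](O)C2 | intermediate
8 | (2R,3R)-2-[2-[(2R,3R)-2-(3,4-dihydroxyphenyl)-3,5,7-trihydroxychroman-8-yl]-4,5-dihydroxyphenyl]chromane-3,5,7-triol, CNP0353739.3 | Oc1cc(O)c2c(c1)O[C@H](c1cc(O)c(O)cc1-c1c(O)cc(O)c3c1O[C@H](c1ccc(O)c(O)c1)[C@H](O)C3)[C@H](O)C2 | target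

**Totals**
Total step count: 5. Longest linear sequence: 4 steps (1 → 2 → 4 → 7 → 8); step 3 is the one-step side branch from 2 to 5.

**Three steps most likely to fail**

Step 2 (the proposed new step). The six-membered ring has to close through a seven-membered metallacycle, and silane redistribution or loss of the silyl group could compete. The fallback uses known chemistry; it sets out from 2 (and uses 5) and comes back to the route at 8. Ring A of 2 is blocked with NBS (2.1 equiv, CH2Cl2, 0 °C to rt) to give 6,8-dibromo-5,7,3',4'-tetra-O-benzyl-(−)-epicatechin F1. With both ring A positions filled, NIS and catalytic CF3CO2H in MeCN iodinate the most electron-rich free position of ring B, C6' (para to the 3'-benzyloxy group), to give 6,8-dibromo-6'-iodo-5,7,3',4'-tetra-O-benzyl-(−)-epicatechin F2. Bromide 5 is turned by Miyaura borylation (B2pin2, Pd(OAc)2, SPhos, KOAc, dioxane, 90 °C) into 5,7,3',4'-tetra-O-benzyl-8-(4,4,5,5-tetramethyl-1,3,2-dioxaborolan-2-yl)-(−)-epicatechin F3. Suzuki–Miyaura coupling of F2 with F3 (Pd(PPh3)4, K3PO4, dioxane/H2O, 70 °C) takes place at the C–I bond, because the two doubly ortho-alkoxylated C–Br bonds add to zerovalent palladium much more slowly, and gives 6,8-dibromo-5,7,3',4'-tetra-O-benzyl-(−)-epicatechin-(6'→8)-5,7,3',4'-tetra-O-benzyl-(−)-epicatechin F4. Hydrogenolysis (H2, Pd(OH)2/C, Et3N, THF/MeOH) removes the eight benzyl groups and both bromine atoms and gives 8.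

Step 4. The coupling builds a biaryl with three ortho substituents from an electron-rich, doubly ortho-substituted bromide; loss of silicon from 4 or of bromine from 5 would return 2, which can be recycled. The fallback replaces silicon by boron as the transmetalating group; it sets out from 4 and comes back at 7. Tamao–Fleming oxidation of 4 (30% H2O2, KF, KHCO3, THF/MeOH, rt) gives 6'-hydroxy-5,7,3',4'-tetra-O-benzyl-(−)-epicatechin F5. PhNTf2 and K2CO3 in DMF triflate the phenol, not the secondary alcohol, to give 5,7,3',4'-tetra-O-benzyl-6'-(trifluoromethanesulfonyloxy)-(−)-epicatechin F6. Miyaura borylation (B2pin2, Pd(dppf)Cl2, KOAc, dioxane, 90 °C) gives 5,7,3',4'-tetra-O-benzyl-6'-(4,4,5,5-tetramethyl-1,3,2-dioxaborolan-2-yl)-(−)-epicatechin F7. Suzuki–Miyaura coupling of F7 with 5 (Pd(OAc)2, SPhos, K3PO4, toluene/H2O, 90 °C) gives 7.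

Step 5. Eight benzyl ethers must be removed, the deca-hydroxy product is easily oxidised, and over-reduction of the benzylic C2–O bonds is possible. The fallback changes from reductive cleavage on a metal surface to Lewis-acid ionisation with a cation scavenger; it sets out from 7 and comes back at 8. Treating 7 with BCl3 and pentamethylbenzene in CH2Cl2 at −78 °C, then quenching with MeOH, cleaves the aryl benzyl ethers while pentamethylbenzene traps the benzyl cations before they can alkylate ring A; this fallback makes no new compound (F0).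

**Further compounds**
F1 | step 2 | 6,8-dibromo-5,7,3',4'-tetra-O-benzyl-(−)-epicatechin (2R,3R) | c1ccccc1COc1c(Br)c(OCc2ccccc2)c2c(c1Br)O[C@H](c1ccc(OCc3ccccc3)c(OCc3ccccc3)c1)[C@H](O)C2
F2 | step 2 | 6,8-dibromo-6'-iodo-5,7,3',4'-tetra-O-benzyl-(−)-epicatechin (2R,3R) | c1ccccc1COc1c(Br)c(OCc2ccccc2)c2c(c1Br)O[C@H](c1cc(OCc3ccccc3)c(OCc3ccccc3)cc1I)[C@H](O)C2
F3 | step 2 | 5,7,3',4'-tetra-O-benzyl-8-(4,4,5,5-tetramethyl-1,3,2-dioxaborolan-2-yl)-(−)-epicatechin (2R,3R) | c1ccccc1COc1cc(OCc2ccccc2)c2c(c1B3OC(C)(C)C(C)(C)O3)O[C@H](c1ccc(OCc3ccccc3)c(OCc3ccccc3)c1)[C@H](O)C2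
F4 | step 2 | 6,8-dibromo-5,7,3',4'-tetra-O-benzyl-(−)-epicatechin-(6'→8)-5,7,3',4'-tetra-O-benzyl-(−)-epicatechin (both units 2R,3R) | c1ccccc1COc1c(Br)c(OCc2ccccc2)c2c(c1Br)O[C@H](c1cc(OCc3ccccc3)c(OCc3ccccc3)cc1-c1c(OCc3ccccc3)cc(OCc3ccccc3)c3c1O[C@H](c1ccc(OCc4ccccc4)c(OCc4ccccc4)c1)[C@H](O)C3)[C@H](O)C2
F5 | step 4 | 6'-hydroxy-5,7,3',4'-tetra-O-benzyl-(−)-epicatechin (2R,3R) | c1ccccc1COc1cc(OCc2ccccc2)c2c(c1)O[C@H](c1cc(OCc3ccccc3)c(OCc3ccccc3)cc1O)[C@H](O)C2
F6 | step 4 | 5,7,3',4'-tetra-O-benzyl-6'-(trifluoromethanesulfonyloxy)-(−)-epicatechin (2R,3R) | c1ccccc1COc1cc(OCc2ccccc2)c2c(c1)O[C@H](c1cc(OCc3ccccc3)c(OCc3ccccc3)cc1OS(=O)(=O)C(F)(F)F)[C@H](O)C2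
F7 | step 4 | 5,7,3',4'-tetra-O-benzyl-6'-(4,4,5,5-tetramethyl-1,3,2-dioxaborolan-2-yl)-(−)-epicatechin (2R,3R) | c1ccccc1COc1cc(OCc2ccccc2)c2c(c1)O[C@H](c1cc(OCc3ccccc3)c(OCc3ccccc3)cc1B3OC(C)(C)C(C)(C)O3)[C@H](O)C2
F0 | step 5 | none | none
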